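## Retrosynthetic overview

1. The cyclohexenone ring is made last: its C1–C6 bond is closed by adding a carbene-generated acyl anion (Breslow intermediate), formed from a chain aldehyde, to the ketone of a (Z)-enone α-keto ester already esterified to the trimer. This sets the quaternary C1.
2. The (Z)-2,7-dioxohept-3-enoate chain comes from the only free hydroxyl of the silylated trimer, oxalyl chloride and 4-pentynal (chlorooxalate, copper acetylide acylation, Lindlar reduction).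
3. The trimer comes from a C4-activated epicatechin plus the catechin–catechin dimer (4β→8 bond); the dimer comes from a C4-activated catechin plus tetra-silyl catechin (4α→8 bond).
4. All flavan rings are bought intact as (+)-catechin and (−)-epicatechin. Silyl ethers are used as the only protecting groups so the final deprotection leaves the cyclohexene alone.
5. Ring order: flavan rings (purchased), then the interflavan bonds from the bottom up, then the cyclohexenone ring.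

## Notation and assumptions

- TBS = tert-butyldimethylsilyl. U, M, L = upper (epicatechin), middle (catechin) and lower (catechin) units.
- "Per-TBS trimer" = TBS on O5, O7, O3', O4' of all three units and on O3 of U and M (14 silyl groups). "Per-TBS dimer" = the same pattern on two units with O3 of the upper unit silylated (9 silyl groups).
- Assumption: which antipode of the aminoindanol triazolium salt gives the 1S carbinol cannot be predicted with certainty for this substrate. Both are commercial; the one for step 11 is assigned by a model run on the catechin mono-ester.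
- Assumption: silyl-protected flavans behave like their benzyl-protected counterparts in steps 3, 4, 6 and 7. That reaction type is established only for benzyl ethers, so these steps are untested adaptations.

## Route

Step 1
Reactants: 1 (+)-catechin
Product: 2 5,7,3',4'-tetra-O-TBS-(+)-catechin (3-OH free)
Conditions: TBSCl (4.4 equiv), imidazole (9 equiv), DMF, 0 °C to rt
Reagents that add atoms: tert-butyldimethylsilyl chloride, CC(C)(C)[Si](C)(C)Cl
Why: Imidazole-promoted O-silylation is much faster at the four phenols than at the hindered secondary 3-OH, so the alcohol stays free and no stereocentre is touched.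

Step 2
Reactants: 1 (+)-catechin
Product: 3 3,5,7,3',4'-penta-O-TBS-(+)-catechin
Conditions: TBSOTf (6.5 equiv), 2,6-lutidine (10 equiv), CH2Cl2/THF, 0 °C to rt
Reagents that add atoms: tert-butyldimethylsilyl triflate, CC(C)(C)[Si](C)(C)OS(=O)(=O)C(F)(F)F
Why: The silyl triflate/lutidine system (exhaustive O-silylation) also caps the secondary 3-OH, giving a flavan with no free hydroxyl for clean C4 activation.

Step 3
Reactants: 3 penta-O-TBS-(+)-catechin
Product: 4 4β-(2-ethoxyethoxy)-3,5,7,3',4'-penta-O-TBS-catechin (2,3-trans, 3,4-cis)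
Conditions: DDQ (2 equiv), 2-ethoxyethanol (5 equiv), CH2Cl2, rt
Reagents that add atoms: 2-ethoxyethanol, CCOCCO
Why: DDQ removes hydride from the C4–H activated by the 5,7-dioxygenated ring (oxidative benzylic etherification) and the alcohol traps the cation anti to the C2 aryl group; the C4 configuration is lost again on ionisation in step 4.

Step 4
Reactants: 4 C4-activated penta-O-TBS-catechin; 2 tetra-O-TBS-catechin (3 equiv, excess recovered)
Product: 5 per-TBS catechin-(4α→8)-catechin with the lower-unit 3-OH free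
Conditions: TMSOTf (0.5 equiv), 4 Å MS, CH2Cl2, −78 °C; Et3N quench
Reagents that add atoms: none
Why: Lewis-acid ionisation of the C4 ether gives a benzylic cation that the electron-rich C8 of the excess nucleophile attacks (Friedel–Crafts-type flavan condensation) anti to the bulky 3β-OTBS group, which sets the 4α (3,4-trans) centre.

Step 5
Reactants: 6 (−)-epicatechin
Product: 7 3,5,7,3',4'-penta-O-TBS-(−)-epicatechin
Conditions: TBSOTf (6.5 equiv), 2,6-lutidine (10 equiv), CH2Cl2/THF, 0 °C to rt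
Reagents that add atoms: tert-butyldimethylsilyl triflate, CC(C)(C)[Si](C)(C)OS(=O)(=O)C(F)(F)F
Why: Exhaustive O-silylation as in step 2; the axial 3-OH still reacts with the triflate and no stereocentre is touched.

Step 6
Reactants: 7 penta-O-TBS-(−)-epicatechin
Product: 8 4β-(2-ethoxyethoxy)-3,5,7,3',4'-penta-O-TBS-epicatechin (2,3-cis, 3,4-trans)
Conditions: DDQ (2 equiv), 2-ethoxyethanol (5 equiv), CH2Cl2, rt
Reagents that add atoms: 2-ethoxyethanol, CCOCCO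
Why: Same oxidative benzylic etherification as step 3; the alcohol enters anti to both the 2α-aryl and the 3α-OTBS group.

Step 7
Reactants: 8 C4-activated penta-O-TBS-epicatechin; 5 per-TBS dimer (2.5 equiv, excess recovered)
Product: 9 per-TBS epicatechin-(4β→8)-catechin-(4α→8)-catechin with the L 3-OH free
Conditions: TMSOTf (0.5 equiv), 4 Å MS, CH2Cl2, −78 to −40 °C; Et3N quench
Reagents that add atoms: none
Why: The cation from 8 is attacked on its β face, anti to both the 2α-aryl and the 3α-OTBS group, by the only free C8 of the dimer (its upper unit), a Friedel–Crafts-type flavan condensation that sets the 4β centre.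

Step 8
Reactants: 10 4-pentyn-1-ol
Product: 11 4-pentynal
Conditions: PhI(OAc)2 (1.1 equiv), TEMPO (10 mol%), CH2Cl2, rt; careful distillation
Reagents that add atoms: none
Why: Oxoammonium (TEMPO) oxidation takes the primary alcohol to the aldehyde without over-oxidation and leaves the terminal alkyne alone.

Step 9
Reactants: 9 per-TBS trimer alcohol; 12 oxalyl chloride (5 equiv); 11 4-pentynal (2 equiv)
Product: 14 per-TBS trimer L-3-O-(2,7-dioxohept-3-ynoate), via trimer chlorooxalate 13 (not isolated)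
Conditions: (i) (COCl)2, 2,6-lutidine (1.5 equiv), CH2Cl2, −20 to 0 °C, evaporate; (ii) 11, CuI (10 mol%), Et3N (2.5 equiv), THF, 0 °C to rt
Reagents that add atoms: none
Why: The single free hydroxyl is converted by excess oxalyl chloride into the chlorooxalate, which then acylates the copper acetylide of the terminal alkyne (copper-catalysed acyl-Sonogashira-type coupling) to give the alkynyl α-keto ester; the aliphatic aldehyde is tolerated.

Step 10
Reactants: 14 per-TBS trimer alkynyl α-keto ester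
Product: 15 per-TBS trimer L-3-O-[(Z)-2,7-dioxohept-3-enoate]
Conditions: H2 (1 atm), Lindlar catalyst, quinoline, EtOAc, 0 °C, stopped at one equivalent; filtered and used at once
Reagents that add atoms: none
Why: Syn addition of hydrogen on poisoned palladium (Lindlar semihydrogenation) stops at the Z-enone, the only geometry that can later close a six-membered ring; aldehyde and silyl ethers are inert.

Step 11
Reactants: 15 per-TBS trimer (Z)-enone keto-aldehyde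
Product: 16 per-TBS trimer L-3-O-[(1S)-1-hydroxy-6-oxocyclohex-2-ene-1-carboxylate]
Conditions: N-C6F5 cis-aminoindanol triazolium BF4 (20 mol%, antipode giving the 1S carbinol), i-Pr2NEt (20 mol%), toluene (0.01 M), 0 °C to rt, dark
Reagents that add atoms: none
Why: Proposed new method: the carbene adds to the unhindered aliphatic aldehyde to give a Breslow intermediate (acyl anion equivalent) whose only geometrically feasible intramolecular reaction is 6-exo 1,2-addition to the highly electrophilic α-keto ester carbonyl across the Z-alkene (Stetter closure would need a four-membered ring), and the chiral triazolium shields one ketone face so that the quaternary C1 is formed as S under catalyst control; the closest known reactions are the enantioselective NHC-catalysed intramolecular aldehyde–ketone crossed benzoin cyclisation and the intermolecular cross-benzoin of aliphatic aldehydes with α-keto esters.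

Step 12
Reactants: 16 per-TBS trimer hydroxy-oxo-cyclohexene carboxylate
Product: 17 CNP0159807.2
Conditions: HF·pyridine (excess), pyridine, THF, 0 °C to rt, 36 h; Me3SiOMe quench; Sephadex LH-20 then C18 HPLC
Reagents that add atoms: none
Why: Fluoride cleaves all fourteen Si–O bonds (global desilylation) under weakly acidic buffered conditions that the base-sensitive β-keto ester, the cyclohexene and the acid-sensitive interflavan bonds should tolerate; no stereocentre is affected.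

## Compound list

1 | (+)-catechin, (2R,3S) | O[C@H]1Cc2c(O)cc(O)cc2O[C@@H]1c1ccc(O)c(O)c1 | starting material

2 | 5,7,3',4'-tetra-O-TBS-(+)-catechin | O[C@H]1Cc2c(O[Si](C)(C)C(C)(C)C)cc(O[Si](C)(C)C(C)(C)C)cc2O[C@@H]1c1ccc(O[Si](C)(C)C(C)(C)C)c(O[Si](C)(C)C(C)(C)C)c1 | intermediate

3 | 3,5,7,3',4'-penta-O-TBS-(+)-catechin | CC(C)(C)[Si](C)(C)O[C@H]1Cc2c(O[Si](C)(C)C(C)(C)C)cc(O[Si](C)(C)C(C)(C)C)cc2O[C@@H]1c1ccc(O[Si](C)(C)C(C)(C)C)c(O[Si](C)(C)C(C)(C)C)c1 | intermediate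

4 | 4β-(2-ethoxyethoxy)-penta-O-TBS-catechin | CCOCCO[C@H]1c2c(O[Si](C)(C)C(C)(C)C)cc(O[Si](C)(C)C(C)(C)C)cc2O[C@H](c2ccc(O[Si](C)(C)C(C)(C)C)c(O[Si](C)(C)C(C)(C)C)c2)[C@H]1O[Si](C)(C)C(C)(C)C | intermediate

5 | per-TBS catechin-(4α→8)-catechin, lower 3-OH free | O[C@H]1Cc2c(O[Si](C)(C)C(C)(C)C)cc(O[Si](C)(C)C(C)(C)C)c([C@@H]3c4c(O[Si](C)(C)C(C)(C)C)cc(O[Si](C)(C)C(C)(C)C)cc4O[C@H](c4ccc(O[Si](C)(C)C(C)(C)C)c(O[Si](C)(C)C(C)(C)C)c4)[C@H]3O[Si](C)(C)C(C)(C)C)c2O[C@@H]1c1ccc(O[Si](C)(C)C(C)(C)C)c(O[Si](C)(C)C(C)(C)C)c1 | intermediate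

6 | (−)-epicatechin, (2R,3R) | O[C@@H]1Cc2c(O)cc(O)cc2O[C@@H]1c1ccc(O)c(O)c1 | starting material

7 | 3,5,7,3',4'-penta-O-TBS-(−)-epicatechin | CC(C)(C)[Si](C)(C)O[C@@H]1Cc2c(O[Si](C)(C)C(C)(C)C)cc(O[Si](C)(C)C(C)(C)C)cc2O[C@@H]1c1ccc(O[Si](C)(C)C(C)(C)C)c(O[Si](C)(C)C(C)(C)C)c1 | intermediate

8 | 4β-(2-ethoxyethoxy)-penta-O-TBS-epicatechin | CCOCCO[C@H]1c2c(O[Si](C)(C)C(C)(C)C)cc(O[Si](C)(C)C(C)(C)C)cc2O[C@H](c2ccc(O[Si](C)(C)C(C)(C)C)c(O[Si](C)(C)C(C)(C)C)c2)[C@@H]1O[Si](C)(C)C(C)(C)C | intermediate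

9 | per-TBS epicatechin-(4β→8)-catechin-(4α→8)-catechin, L 3-OH free | O[C@H]1Cc2c(O[Si](C)(C)C(C)(C)C)cc(O[Si](C)(C)C(C)(C)C)c([C@@H]3c4c(O[Si](C)(C)C(C)(C)C)cc(O[Si](C)(C)C(C)(C)C)c([C@H]5c6c(O[Si](C)(C)C(C)(C)C)cc(O[Si](C)(C)C(C)(C)C)cc6O[C@H](c6ccc(O[Si](C)(C)C(C)(C)C)c(O[Si](C)(C)C(C)(C)C)c6)[C@@H]5O[Si](C)(C)C(C)(C)C)c4O[C@H](c4ccc(O[Si](C)(C)C(C)(C)C)c(O[Si](C)(C)C(C)(C)C)c4)[C@H]3O[Si](C)(C)C(C)(C)C)c2O[C@@H]1c1ccc(O[Si](C)(C)C(C)(C)C)c(O[Si](C)(C)C(C)(C)C)c1 | intermediate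

10 | 4-pentyn-1-ol | C#CCCCO | starting material

11 | 4-pentynal | C#CCCC=O | intermediate

12 | oxalyl chloride | ClC(=O)C(=O)Cl | starting material

13 | per-TBS trimer L-3-O-chlorooxalate | ClC(=O)C(=O)O[C@H]1Cc2c(O[Si](C)(C)C(C)(C)C)cc(O[Si](C)(C)C(C)(C)C)c([C@@H]3c4c(O[Si](C)(C)C(C)(C)C)cc(O[Si](C)(C)C(C)(C)C)c([C@H]5c6c(O[Si](C)(C)C(C)(C)C)cc(O[Si](C)(C)C(C)(C)C)cc6O[C@H](c6ccc(O[Si](C)(C)C(C)(C)C)c(O[Si](C)(C)C(C)(C)C)c6)[C@@H]5O[Si](C)(C)C(C)(C)C)c4O[C@H](c4ccc(O[Si](C)(C)C(C)(C)C)c(O[Si](C)(C)C(C)(C)C)c4)[C@H]3O[Si](C)(C)C(C)(C)C)c2O[C@@H]1c1ccc(O[Si](C)(C)C(C)(C)C)c(O[Si](C)(C)C(C)(C)C)c1 | intermediate (not isolated)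

14 | per-TBS trimer L-3-O-(2,7-dioxohept-3-ynoate) | O=CCCC#CC(=O)C(=O)O[C@H]1Cc2c(O[Si](C)(C)C(C)(C)C)cc(O[Si](C)(C)C(C)(C)C)c([C@@H]3c4c(O[Si](C)(C)C(C)(C)C)cc(O[Si](C)(C)C(C)(C)C)c([C@H]5c6c(O[Si](C)(C)C(C)(C)C)cc(O[Si](C)(C)C(C)(C)C)cc6O[C@H](c6ccc(O[Si](C)(C)C(C)(C)C)c(O[Si](C)(C)C(C)(C)C)c6)[C@@H]5O[Si](C)(C)C(C)(C)C)c4O[C@H](c4ccc(O[Si](C)(C)C(C)(C)C)c(O[Si](C)(C)C(C)(C)C)c4)[C@H]3O[Si](C)(C)C(C)(C)C)c2O[C@@H]1c1ccc(O[Si](C)(C)C(C)(C)C)c(O[Si](C)(C)C(C)(C)C)c1 | intermediate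

15 | per-TBS trimer L-3-O-[(Z)-2,7-dioxohept-3-enoate] | O=CCC/C=C\C(=O)C(=O)O[C@H]1Cc2c(O[Si](C)(C)C(C)(C)C)cc(O[Si](C)(C)C(C)(C)C)c([C@@H]3c4c(O[Si](C)(C)C(C)(C)C)cc(O[Si](C)(C)C(C)(C)C)c([C@H]5c6c(O[Si](C)(C)C(C)(C)C)cc(O[Si](C)(C)C(C)(C)C)cc6O[C@H](c6ccc(O[Si](C)(C)C(C)(C)C)c(O[Si](C)(C)C(C)(C)C)c6)[C@@H]5O[Si](C)(C)C(C)(C)C)c4O[C@H](c4ccc(O[Si](C)(C)C(C)(C)C)c(O[Si](C)(C)C(C)(C)C)c4)[C@H]3O[Si](C)(C)C(C)(C)C)c2O[C@@H]1c1ccc(O[Si](C)(C)C(C)(C)C)c(O[Si](C)(C)C(C)(C)C)c1 | intermediate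

16 | per-TBS trimer L-3-O-[(1S)-1-hydroxy-6-oxocyclohex-2-ene-1-carboxylate] | O=C1CCC=C[C@@]1(O)C(=O)O[C@H]1Cc2c(O[Si](C)(C)C(C)(C)C)cc(O[Si](C)(C)C(C)(C)C)c([C@@H]3c4c(O[Si](C)(C)C(C)(C)C)cc(O[Si](C)(C)C(C)(C)C)c([C@H]5c6c(O[Si](C)(C)C(C)(C)C)cc(O[Si](C)(C)C(C)(C)C)cc6O[C@H](c6ccc(O[Si](C)(C)C(C)(C)C)c(O[Si](C)(C)C(C)(C)C)c6)[C@@H]5O[Si](C)(C)C(C)(C)C)c4O[C@H](c4ccc(O[Si](C)(C)C(C)(C)C)c(O[Si](C)(C)C(C)(C)C)c4)[C@H]3O[Si](C)(C)C(C)(C)C)c2O[C@@H]1c1ccc(O[Si](C)(C)C(C)(C)C)c(O[Si](C)(C)C(C)(C)C)c1 | intermediate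

17 | CNP0159807.2: epicatechin-(4β→8)-catechin-(4α→8)-catechin, lower-unit 3-O-[(1S)-1-hydroxy-6-oxocyclohex-2-ene-1-carboxylate] | O=C1CCC=C[C@@]1(O)C(=O)O[C@H]1Cc2c(O)cc(O)c([C@@H]3c4c(O)cc(O)c([C@H]5c6c(O)cc(O)cc6O[C@H](c6ccc(O)c(O)c6)[C@@H]5O)c4O[C@H](c4ccc(O)c(O)c4)[C@H]3O)c2O[C@@H]1c1ccc(O)c(O)c1 | target

## Step count and risk

Total step count: 12. Longest linear sequence: 8 steps (1 → 3 → 4 → 5 → 9 → 14 → 15 → 16 → 17, i.e. steps 2, 3, 4, 7, 9, 10, 11, 12).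

The three steps most likely to fail:

**Step 11 (carbene ring closure on the full trimer).** The carbene may isomerise the Z-enone, or the large chiral ester may erode face selectivity, and C1 epimers would be hard to separate at this size. The fallback builds the ring on the monomer and carries it through both couplings. It sets out from 2: with 12 this gives the monomer chlorooxalate F1, which is coupled with 11 (CuI, Et3N) to the monomer alkynyl keto ester F2. Lindlar reduction gives the monomer Z-enone F3, and the same carbene cyclisation gives tetra-O-TBS-catechin 3-O-[(1S)-1-hydroxy-6-oxocyclohex-2-ene-1-carboxylate] F4. On this small substrate both catalyst antipodes can be screened and the C1 epimers separated on silica. F4 then acts as the C8 nucleophile toward 4 (TMSOTf, −78 °C; the tertiary OH may be silylated in passing and is freed in step 12) to give the dimer ester F5. F5 is coupled with 8 under the conditions of step 7, and the route is rejoined at 16.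

**Step 10 (Z-enone by semihydrogenation).** Over-reduction or Z-to-E drift of the very electrophilic enone is possible. The fallback fixes the alkene geometry before the ketone exists. It sets out from 11 and 13: 11 is converted to 5,5-dimethoxypent-1-yne F6 (HC(OMe)3, TsOH), then stannylated (n-BuLi; Bu3SnCl) to tributyl(5,5-dimethoxypent-1-ynyl)stannane F7. Syn-hydrozirconation and protonolysis (Cp2Zr(H)Cl; H2O) give (Z)-tributyl(5,5-dimethoxypent-1-enyl)stannane F8. Stille acylation of chlorooxalate 13 with F8 (Pd2(dba)3, tri(2-furyl)phosphine, toluene, rt) gives the Z-enone dimethyl acetal F9 with retention of geometry. Mild acetal hydrolysis (LiBF4, wet MeCN) rejoins the route at 15.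

**Step 7 (trimer-forming coupling).** With silyl in place of benzyl ethers the electrophile may self-condense through its own free C8, or react at C6 of the dimer. The fallback caps that position. It sets out from 8: NBS (CH2Cl2, −78 to 0 °C) gives 8-bromo-4β-(2-ethoxyethoxy)-penta-O-TBS-epicatechin F10, which cannot self-condense. It is coupled with only 1.2 equiv of 5 (TMSOTf, −78 °C) to give the 8-bromo per-TBS trimer F11. Hydrodebromination (H2, Pd/C, Et3N, EtOAc; no alkene is present at this stage) rejoins the route at 9.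

## Further compounds

F1 | step 11 | tetra-O-TBS-catechin 3-O-chlorooxalate | ClC(=O)C(=O)O[C@H]1Cc2c(O[Si](C)(C)C(C)(C)C)cc(O[Si](C)(C)C(C)(C)C)cc2O[C@@H]1c1ccc(O[Si](C)(C)C(C)(C)C)c(O[Si](C)(C)C(C)(C)C)c1

F2 | step 11 | tetra-O-TBS-catechin 3-O-(2,7-dioxohept-3-ynoate) | O=CCCC#CC(=O)C(=O)O[C@H]1Cc2c(O[Si](C)(C)C(C)(C)C)cc(O[Si](C)(C)C(C)(C)C)cc2O[C@@H]1c1ccc(O[Si](C)(C)C(C)(C)C)c(O[Si](C)(C)C(C)(C)C)c1

F3 | step 11 | tetra-O-TBS-catechin 3-O-[(Z)-2,7-dioxohept-3-enoate] | O=CCC/C=C\C(=O)C(=O)O[C@H]1Cc2c(O[Si](C)(C)C(C)(C)C)cc(O[Si](C)(C)C(C)(C)C)cc2O[C@@H]1c1ccc(O[Si](C)(C)C(C)(C)C)c(O[Si](C)(C)C(C)(C)C)c1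

F4 | step 11 | tetra-O-TBS-catechin 3-O-[(1S)-1-hydroxy-6-oxocyclohex-2-ene-1-carboxylate] | O=C1CCC=C[C@@]1(O)C(=O)O[C@H]1Cc2c(O[Si](C)(C)C(C)(C)C)cc(O[Si](C)(C)C(C)(C)C)cc2O[C@@H]1c1ccc(O[Si](C)(C)C(C)(C)C)c(O[Si](C)(C)C(C)(C)C)c1

F5 | step 11 | per-TBS catechin-(4α→8)-catechin lower-unit 3-O-[(1S)-1-hydroxy-6-oxocyclohex-2-ene-1-carboxylate] | O=C1CCC=C[C@@]1(O)C(=O)O[C@H]1Cc2c(O[Si](C)(C)C(C)(C)C)cc(O[Si](C)(C)C(C)(C)C)c([C@@H]3c4c(O[Si](C)(C)C(C)(C)C)cc(O[Si](C)(C)C(C)(C)C)cc4O[C@H](c4ccc(O[Si](C)(C)C(C)(C)C)c(O[Si](C)(C)C(C)(C)C)c4)[C@H]3O[Si](C)(C)C(C)(C)C)c2O[C@@H]1c1ccc(O[Si](C)(C)C(C)(C)C)c(O[Si](C)(C)C(C)(C)C)c1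

F6 | step 10 | 5,5-dimethoxypent-1-yne | C#CCCC(OC)OC

F7 | step 10 | tributyl(5,5-dimethoxypent-1-yn-1-yl)stannane | CCCC[Sn](CCCC)(CCCC)C#CCCC(OC)OC

F8 | step 10 | (Z)-tributyl(5,5-dimethoxypent-1-en-1-yl)stannane | CCCC[Sn](CCCC)(CCCC)/C=C\CCC(OC)OC

F9 | step 10 | per-TBS trimer L-3-O-[(Z)-7,7-dimethoxy-2-oxohept-3-enoate] | COC(OC)CC/C=C\C(=O)C(=O)O[C@H]1Cc2c(O[Si](C)(C)C(C)(C)C)cc(O[Si](C)(C)C(C)(C)C)c([C@@H]3c4c(O[Si](C)(C)C(C)(C)C)cc(O[Si](C)(C)C(C)(C)C)c([C@H]5c6c(O[Si](C)(C)C(C)(C)C)cc(O[Si](C)(C)C(C)(C)C)cc6O[C@H](c6ccc(O[Si](C)(C)C(C)(C)C)c(O[Si](C)(C)C(C)(C)C)c6)[C@@H]5O[Si](C)(C)C(C)(C)C)c4O[C@H](c4ccc(O[Si](C)(C)C(C)(C)C)c(O[Si](C)(C)C(C)(C)C)c4)[C@H]3O[Si](C)(C)C(C)(C)C)c2O[C@@H]1c1ccc(O[Si](C)(C)C(C)(C)C)c(O[Si](C)(C)C(C)(C)C)c1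

F10 | step 7 | 8-bromo-4β-(2-ethoxyethoxy)-penta-O-TBS-epicatechin | CCOCCO[C@H]1c2c(O[Si](C)(C)C(C)(C)C)cc(O[Si](C)(C)C(C)(C)C)c(Br)c2O[C@H](c2ccc(O[Si](C)(C)C(C)(C)C)c(O[Si](C)(C)C(C)(C)C)c2)[C@@H]1O[Si](C)(C)C(C)(C)C

F11 | step 7 | per-TBS trimer with 8-bromo upper unit, L 3-OH free | O[C@H]1Cc2c(O[Si](C)(C)C(C)(C)C)cc(O[Si](C)(C)C(C)(C)C)c([C@@H]3c4c(O[Si](C)(C)C(C)(C)C)cc(O[Si](C)(C)C(C)(C)C)c([C@H]5c6c(O[Si](C)(C)C(C)(C)C)cc(O[Si](C)(C)C(C)(C)C)c(Br)c6O[C@H](c6ccc(O[Si](C)(C)C(C)(C)C)c(O[Si](C)(C)C(C)(C)C)c6)[C@@H]5O[Si](C)(C)C(C)(C)C)c4O[C@H](c4ccc(O[Si](C)(C)C(C)(C)C)c(O[Si](C)(C)C(C)(C)C)c4)[C@H]3O[Si](C)(C)C(C)(C)C)c2O[C@@H]1c1ccc(O[Si](C)(C)C(C)(C)C)c(O[Si](C)(C)C(C)(C)C)c1
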